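## Analysis of the target

Betaethrin E (18) is an achiral, tri-ortho-substituted diaryl ether. Ring A is the benzyl palmitate ring: C1 carries the CH2O-palmitoyl group, C3 a methoxy group, C5 a free hydroxyl and C6 the ether oxygen. Ring B is a methyl 4-methylbenzoate oxygenated at both ortho positions: C1' carries the ether oxygen, C3' the methyl group, C5' a hydroxyl and C6' the methyl ester. There is no stereocentre, so every stereocentre that appears on the way is transient and needs no control. The sensitive groups are the benzylic ester (lost on hydrogenolysis, with alkoxides and with strong Lewis acids), the two free phenols on electron-rich rings, and the ring B ester, which lies between two oxygen substituents and within reach of the C5 hydroxyl of ring A. Two things make the synthesis hard. The ether oxygen joins C6 of ring A, flanked at C1 and C5, to C1' of ring B next to the ester, so a direct aryl–oxygen coupling is sterically unfavourable; and ring A carries two meta-related oxygen atoms that must end up different, methyl ether at C3 and phenol at C5. The strategy rests on the fact that C3 and C5 of ring A are related like the two carbonyl carbons of a cyclohexane-1,3-dione: there C6 is an sp3 carbon, so the hindered ether can be made as an alkyl aryl ether, and C3 (between two CH2 groups) differs sterically from C5 (next to substituted C6), so one becomes an enol ether and the other stays a ketone before the ring is aromatic.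

## Retrosynthetic reasoning

**18 ⇒ 16 + 17.** The benzylic C–O ester bond is cut first. The palmitate is the most fragile group and would not survive hydrogenolysis, alkoxide or fluoride treatment, so it is introduced last. The forward reaction must esterify the primary benzylic hydroxyl of triol 16 in the presence of two phenols. A Mitsunobu reaction does this because it activates the alcohol, and the most acidic partner, palmitic acid 17, becomes the nucleophile.

**16 ⇒ 15 ⇒ 14.** The benzylic hydroxyl is masked as a silyl ether and the ring B phenol (O at C5') as a benzyl ether. Benzyl is used on ring B so that its removal is a hydrogenolysis carried out before the benzylic ester exists; a methyl ether would call for a Lewis-acid demethylation at the very end, next to that ester. The silyl ether lasts one step longer so that the benzylic carbon is never a free alcohol under hydrogen.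

**14 ⇒ 12.** Ring A is taken out of the aromatic oxidation level by adding hydrogen to C1 and C6. The C5 phenol becomes a ketone, the C3 methyl ether a vinylogous ester, and C6 an sp3 carbon bearing the aryloxy group. What is gained is that the crowded ether no longer has to be made between two arenes. The forward step is a catalytic aerobic dehydrogenation of a cyclohexenone to a phenol.

**12 ⇒ 11.** The O–CH3 bond of the enol ether is cut to reveal dione 11. Its two carbonyl groups differ only in their neighbours, and the forward enol etherification has to choose the unhindered C3 carbonyl.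

**11 ⇒ 9.** A carboxyl group is placed back on C2. This makes the malonate origin of C2 and C3 visible and gives the ring-closing step its acyl acceptor. In 9 it is a tert-butyl ester, so the forward removal needs only acid and leaves the ring B methyl ester and the silyl ether untouched.

**9 ⇒ 6 + 7.** This is the key disconnection. The C1–C2 bond is cut as a Michael addition and the C3–C4 bond as a Claisen condensation, which leaves enone 6 and the mixed malonate 7. These bonds are chosen because they place every ring A substituent on an acyclic enone (CH2OSi at the β-carbon C1, aryloxy at the α-carbon C6, the methyl ketone as C4–C5), while the malonate supplies C2, C3 and the C3 oxygen. The forward step must close a six-membered ring through the methyl ketone enolate and leave the ring B ester alone.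

**6 ⇒ 4 + 5.** The C1=C6 double bond is cut by olefination into β-keto phosphonate 4 and aldehyde 5. An aldol condensation of an aryloxyacetone would need a strong base next to the ring B ester and would have a regiochemical choice between the two α-positions. The phosphonate fixes the site of reaction and works under weakly basic conditions.

**4 ⇒ 2 + 3.** The C6–O bond is cut as a metal-carbenoid insertion into the O–H bond of phenol 2, with the diazo phosphonate 3 as carbene source. This is the point where the hindered ether is made, at an sp3 carbon and under neutral conditions, so no enolate or phenoxide is formed beside the ester.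

**2 ⇒ 1.** The benzyl ether is removed to reveal the symmetric diol 1. Ring B is bought with its ester, methyl group and both oxygens in place, and a single mono-alkylation desymmetrises it.

## Alternatives that were turned down

**Alternative 1:** The ether bond O–C1' and the bond from C6' to the carboxyl carbon are cut together, so both rings are used as arenes: a fully substituted ring A phenoxide, an aryne carrying the ring B methoxy and methyl groups, and a one-carbon electrophile. In the forward direction fluoride would release the aryne, the phenoxide would add at the aryne carbon meta to the methoxy group, and the aryl anion formed next to that methoxy group would be carboxylated in the same flask. The product would be 2-methoxy-6-{2-(methoxymethoxy)-4-methoxy-6-[(triisopropylsilyloxy)methyl]phenoxy}-4-methylbenzoic acid A1.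
- For: the regiochemistry follows from the polarisation of 3-alkoxyarynes, and ether and carboxyl arrive in one operation. The plan is convergent, and on convergence and on the number of bond-forming operations it is stronger than the chosen route.
- Against: the nucleophile is a phenoxide substituted at both ortho positions. It should add slowly, while the short-lived aryl anion can be protonated instead of carboxylated and the phenoxide itself can be captured by the carboxylating agent. The ring A partner, with three differentiated oxygen functions, must first be made by a separate sequence, so the methyl ether/phenol problem of ring A is moved and not solved. After A1 an esterification, three deprotections (one a selective ring B demethylation) and the palmitoylation still remain.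
- Comparison: the chosen strategy gives up convergence. In return the ether is made at an sp3 carbon, where crowding matters little, and the ring A oxygens are differentiated within the ring-forming sequence.

**Alternative 2:** Ring A is cut at C1–C2, C2–C3, C4–C5 and C5–C6 into an aryloxy-substituted diazo enone and an alkoxyacetylene. In the forward direction irradiation would trigger a Wolff rearrangement to a vinylketene, followed by [2+2] cycloaddition with the alkyne, four-electron opening of the cyclobutenone and six-electron electrocyclisation. The product would be methyl 2-{2-hydroxy-4-methoxy-6-[(tert-butyldimethylsilyloxy)methyl]phenoxy}-6-methoxy-4-methylbenzoate A2.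
- For: ring A arrives aromatic, with the C5 phenol coming from the ketene oxygen and the C3 methyl ether from the alkyne, so their placement is fixed by mechanism. No dehydrogenation is needed and few steps follow A2. On regiochemical certainty this plan is stronger than the chosen route, where the C3/C5 distinction rests on a steric preference.
- Against: four bonds are made through three reactive intermediates (two ketenes and a strained cyclobutenone), each of which can be intercepted, and the ring B ester and its electron-rich arene are held close to them. The β-aryloxy enone chromophore can isomerise or fragment under irradiation. The diazo ketone and the alkoxyacetylene are hazardous, unstable inputs that must be prepared fresh. The vinyl terminus that closes the ring carries the bulky aryloxy group.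
- Comparison: the chosen strategy uses stable, isolable intermediates and ionic reactions near room temperature, and keeps the uncertainty in one step whose side reactions are reversible.

**Alternative 3:** Ring B is cut at C3'–C4' and C5'–C6' into a 2-pyrone that already carries the ester, the methyl group and the ring A aryloxy group, and a ketene acetal. In the forward direction an inverse-demand Diels–Alder reaction would be followed by loss of the lactone bridge and of an alcohol. The product would be methyl 2-{2-(benzyloxy)-6-[(tert-butyldimethylsilyloxy)methyl]-4-methoxyphenoxy}-6-methoxy-4-methylbenzoate A3.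
- For: the regiochemistry follows from the polarisation of the two partners. The hindered ether could be introduced by addition–elimination on an activated pyrone, which avoids a direct aryl–aryl ether coupling as well as the chosen route does.
- Against: it constructs the ring that needs no construction, since the substitution pattern of ring B is available in one piece as 1. Ring A, with its three differentiated oxygens, would still have to be made separately. The aryloxy group at the pyrone 4-position is a donor and lowers the reactivity of the diene toward an electron-rich dienophile, so forcing conditions are expected. The C5' oxygen arrives as a methyl ether and a selective demethylation is still needed.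
- Comparison: the chosen strategy spends its steps on ring A, where the difficulty lies.

Key step: step 4

Assumption: methyl 2,6-dihydroxy-4-methylbenzoate 1 is treated as a purchasable building block, so that ring B is bought with its ester, its methyl group and both oxygen atoms in place.

## Route

Step 1
Reactants: 1 methyl 2,6-dihydroxy-4-methylbenzoate
Product: 2 methyl 2-(benzyloxy)-6-hydroxy-4-methylbenzoate
Conditions: BnBr (1.0 equiv), K2CO3 (1.1 equiv), acetone, reflux
Reagents that add atoms: benzyl bromide, BrCc1ccccc1
Why: Williamson ether synthesis on a symmetric diol, so there is no regiochemical question. The second alkylation should be slow because the remaining hydroxyl of 2 is locked in a hydrogen bond to the ester carbonyl and is less acidic and less nucleophilic than either hydroxyl of 1.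

Step 2
Reactants: 2 methyl 2-(benzyloxy)-6-hydroxy-4-methylbenzoate; 3 dimethyl (1-diazo-2-oxopropyl)phosphonate
Product: 4 methyl 2-(benzyloxy)-6-{[1-(dimethoxyphosphoryl)-2-oxopropyl]oxy}-4-methylbenzoate
Conditions: Rh2(OAc)4 (2 mol %), PhMe, 80 °C, slow addition of 3 (1.3 equiv)
Reagents that add atoms: none
Why: Rh2(OAc)4-catalysed carbenoid O–H insertion: the electrophilic carbenoid from the diazo compound is trapped by the phenol oxygen (oxonium ylide, then 1,2-proton shift), a reaction type established for phenols and diazo phosphonates. The conditions are neutral, so the crowded C6–O bond is made at an sp3 carbon without an enolate that could attack the neighbouring ester; the new stereocentre is racemic and is removed in step 3.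

Step 3
Reactants: 4 methyl 2-(benzyloxy)-6-{[1-(dimethoxyphosphoryl)-2-oxopropyl]oxy}-4-methylbenzoate; 5 2-(tert-butyldiphenylsilyloxy)acetaldehyde
Product: 6 methyl 2-(benzyloxy)-6-{[(3Z)-5-(tert-butyldiphenylsilyloxy)-2-oxopent-3-en-3-yl]oxy}-4-methylbenzoate
Conditions: LiCl, DBU, MeCN, 0 °C → rt
Reagents that add atoms: none
Why: Horner–Wadsworth–Emmons olefination of a β-keto phosphonate with the mild LiCl/amine base system, which should leave the enolisable aldehyde and the ring B ester alone. The Z enol ether (aryloxy cis to CH2OSi) is expected, as with α-alkoxy phosphonates, but the geometry is of no consequence because both alkene carbons become sp3 in step 4.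

Step 4
Reactants: 6 methyl 2-(benzyloxy)-6-{[(3Z)-5-(tert-butyldiphenylsilyloxy)-2-oxopent-3-en-3-yl]oxy}-4-methylbenzoate; 7 tert-butyl methyl malonate
Product: 9 tert-butyl 3-[3-(benzyloxy)-2-(methoxycarbonyl)-5-methylphenoxy]-2-[(tert-butyldiphenylsilyloxy)methyl]-4,6-dioxocyclohexane-1-carboxylate, via open-chain Michael adduct 8 (not isolated)
Conditions: NaOMe (1.2 equiv), MeOH/THF, 0 → 50 °C; then 1 M HCl, 0 °C, to pH 3
Reagents that add atoms: none
Why: Methoxide converts 7 into its enolate, which adds to the β-carbon of enone 6 (ring A C1) in a Michael reaction and so makes the C1–C2 bond; methanol protonates the resulting C6 enolate to give 8. Equilibrating proton transfer then supplies the methyl ketone enolate at C4, which attacks the methyl ester of the malonate unit in a 6-(enolendo)-exo-trig Claisen acylation, makes the C3–C4 bond, closes the six-membered carbocycle that becomes ring A and expels methoxide. The sequence is pulled forward because the 1,3-dione of 9 is far more acidic than methanol and is deprotonated at once; the closest known reaction type is the Michael–Claisen annulation of malonates with enones that leads to dimedone-type cyclohexane-1,3-diones. Three stereocentres arise (C1, C2, C6): C1 is set in the conjugate addition without any control element, C2 and C6 lie α to carbonyl groups and should equilibrate under the basic conditions toward the all-trans arrangement, and none of this matters because C2 loses its carboxyl in step 5 and C1 and C6 become sp2 in step 7. Two chemoselectivities are needed. First, closure through the C4 enolate onto the malonate ester must win over closure of the C6 enolate onto the ring B ester; that ester is shielded by two ortho oxygen substituents, attack on it would create a quaternary centre in a five-membered benzofuranone, and that product cannot be deprotonated, so it can revert. Second, the methyl ester and not the tert-butyl ester must be the acyl acceptor, which the bulk of the tert-butyl group secures, so that the carboxyl left at C2 can later be removed by acid alone.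

Step 5
Reactants: 9 tert-butyl 3-[3-(benzyloxy)-2-(methoxycarbonyl)-5-methylphenoxy]-2-[(tert-butyldiphenylsilyloxy)methyl]-4,6-dioxocyclohexane-1-carboxylate
Product: 11 methyl 2-(benzyloxy)-6-({2-[(tert-butyldiphenylsilyloxy)methyl]-4,6-dioxocyclohexyl}oxy)-4-methylbenzoate, via beta-keto acid 10 (not isolated)
Conditions: TFA/CH2Cl2 (1:4), 0 °C → rt; concentrate; PhMe, 80 °C
Reagents that add atoms: none
Why: Acidolysis of the tert-butyl ester, then thermal decarboxylation of the β-keto acid through the usual cyclic six-membered transition state. The methyl benzoate, the aryl benzyl ether and the primary tert-butyldiphenylsilyl ether should tolerate dilute TFA at room temperature, and the C2 stereocentre disappears.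

Step 6
Reactants: 11 methyl 2-(benzyloxy)-6-({2-[(tert-butyldiphenylsilyloxy)methyl]-4,6-dioxocyclohexyl}oxy)-4-methylbenzoate
Product: 12 methyl 2-(benzyloxy)-6-({6-[(tert-butyldiphenylsilyloxy)methyl]-4-methoxy-2-oxocyclohex-3-en-1-yl}oxy)-4-methylbenzoate
Conditions: MeOH, camphorsulfonic acid (10 mol %), 3 Å molecular sieves, 40 °C
Reagents that add atoms: methanol, CO
Why: Acid-catalysed enol etherification of a cyclic 1,3-dione under equilibrating conditions. The C3 carbonyl lies between two CH2 groups, whereas an enol ether at C5 would place the methoxy group beside the substituted C6 and suffer allylic 1,2-strain, so the C3 enol ether with the ketone at C5 should predominate.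

Step 7
Reactants: 12 methyl 2-(benzyloxy)-6-({6-[(tert-butyldiphenylsilyloxy)methyl]-4-methoxy-2-oxocyclohex-3-en-1-yl}oxy)-4-methylbenzoate
Product: 14 methyl 2-(benzyloxy)-6-{2-[(tert-butyldiphenylsilyloxy)methyl]-6-hydroxy-4-methoxyphenoxy}-4-methylbenzoate, via cyclohexa-2,5-dienone tautomer 13 (not isolated)
Conditions: Pd(OCOCF3)2 (10 mol %), 2-(dimethylamino)pyridine (20 mol %), TsOH (20 mol %), 4 Å molecular sieves, O2 (1 atm), DMSO, 80 °C
Reagents that add atoms: none
Why: Aerobic dehydrogenation of a cyclohexenone to a phenol with a divalent palladium catalyst: a palladium enolate forms at C6, β-hydride elimination of the C1–H gives dienone 13, and its enolisation gives the aromatic ring, while O2 returns zerovalent palladium to the divalent state. The last two stereocentres vanish, and the ketone at C5 becomes the phenol while the enol ether at C3 becomes the aryl methyl ether.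

Step 8
Reactants: 14 methyl 2-(benzyloxy)-6-{2-[(tert-butyldiphenylsilyloxy)methyl]-6-hydroxy-4-methoxyphenoxy}-4-methylbenzoate
Product: 15 methyl 2-{2-[(tert-butyldiphenylsilyloxy)methyl]-6-hydroxy-4-methoxyphenoxy}-6-hydroxy-4-methylbenzoate
Conditions: H2 (1 atm), Pd/C (10% palladium on carbon), EtOAc, rt
Reagents that add atoms: none
Why: Hydrogenolysis of an aryl benzyl ether. The benzylic C–OSi bond of ring A has a poor leaving group and should survive in a neutral aprotic solvent; the step is placed before the esterification because a benzylic palmitate would not survive it.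

Step 9
Reactants: 15 methyl 2-{2-[(tert-butyldiphenylsilyloxy)methyl]-6-hydroxy-4-methoxyphenoxy}-6-hydroxy-4-methylbenzoate
Product: 16 methyl 2-hydroxy-6-[2-hydroxy-6-(hydroxymethyl)-4-methoxyphenoxy]-4-methylbenzoate
Conditions: HF·pyridine, THF/pyridine, 0 °C → rt
Reagents that add atoms: none
Why: Fluoride-mediated desilylation driven by the strength of the Si–F bond. The buffered, non-basic medium avoids phenoxides next to the ring B ester.

Step 10
Reactants: 16 methyl 2-hydroxy-6-[2-hydroxy-6-(hydroxymethyl)-4-methoxyphenoxy]-4-methylbenzoate; 17 palmitic acid
Product: 18 betaethrin E, methyl 2-{2-[(hexadecanoyloxy)methyl]-6-hydroxy-4-methoxyphenoxy}-6-hydroxy-4-methylbenzoate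
Conditions: 17 (1.05 equiv), PPh3, DIAD, THF, 0 °C → rt
Reagents that add atoms: none
Why: Mitsunobu esterification: the phosphine/azodicarboxylate pair activates only the primary benzylic alcohol as an oxyphosphonium ion. The carboxylic acid is about five pKa units more acidic than either phenol, so it is the carboxylate that is formed and that displaces the leaving group; no stereocentre is involved.

## Compound list

1 | methyl 2,6-dihydroxy-4-methylbenzoate | COC(=O)c1c(O)cc(C)cc1O | starting material
2 | methyl 2-(benzyloxy)-6-hydroxy-4-methylbenzoate | COC(=O)c1c(O)cc(C)cc1OCc1ccccc1 | intermediate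
3 | dimethyl (1-diazo-2-oxopropyl)phosphonate | CC(=O)C(=[N+]=[N-])P(=O)(OC)OC | starting material
4 | methyl 2-(benzyloxy)-6-{[1-(dimethoxyphosphoryl)-2-oxopropyl]oxy}-4-methylbenzoate (racemic) | CC(=O)C(Oc1cc(C)cc(OCc2ccccc2)c1C(=O)OC)P(=O)(OC)OC | intermediate
5 | 2-(tert-butyldiphenylsilyloxy)acetaldehyde | O=CCO[Si](c1ccccc1)(c1ccccc1)C(C)(C)C | starting material
6 | methyl 2-(benzyloxy)-6-{[(3Z)-5-(tert-butyldiphenylsilyloxy)-2-oxopent-3-en-3-yl]oxy}-4-methylbenzoate | CC(=O)/C(Oc1cc(C)cc(OCc2ccccc2)c1C(=O)OC)=C/CO[Si](c1ccccc1)(c1ccccc1)C(C)(C)C | intermediate
7 | tert-butyl methyl malonate | COC(=O)CC(=O)OC(C)(C)C | starting material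
8 | 1-tert-butyl 3-methyl 2-{3-[3-(benzyloxy)-2-(methoxycarbonyl)-5-methylphenoxy]-1-(tert-butyldiphenylsilyloxy)-4-oxopentan-2-yl}propanedioate (mixture of diastereomers) | COC(=O)C(C(=O)OC(C)(C)C)C(CO[Si](c1ccccc1)(c1ccccc1)C(C)(C)C)C(Oc1cc(C)cc(OCc2ccccc2)c1C(=O)OC)C(C)=O | intermediate (not isolated)
9 | tert-butyl 3-[3-(benzyloxy)-2-(methoxycarbonyl)-5-methylphenoxy]-2-[(tert-butyldiphenylsilyloxy)methyl]-4,6-dioxocyclohexane-1-carboxylate (racemic; all-trans isomer drawn; epimerisable) | CC(C)(C)OC(=O)[C@H]1C(=O)CC(=O)[C@@H](Oc2cc(C)cc(OCc3ccccc3)c2C(=O)OC)[C@@H]1CO[Si](c1ccccc1)(c1ccccc1)C(C)(C)C | intermediate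
10 | 3-[3-(benzyloxy)-2-(methoxycarbonyl)-5-methylphenoxy]-2-[(tert-butyldiphenylsilyloxy)methyl]-4,6-dioxocyclohexane-1-carboxylic acid (racemic; all-trans isomer drawn) | OC(=O)[C@H]1C(=O)CC(=O)[C@@H](Oc2cc(C)cc(OCc3ccccc3)c2C(=O)OC)[C@@H]1CO[Si](c1ccccc1)(c1ccccc1)C(C)(C)C | intermediate (not isolated)
11 | methyl 2-(benzyloxy)-6-({2-[(tert-butyldiphenylsilyloxy)methyl]-4,6-dioxocyclohexyl}oxy)-4-methylbenzoate (racemic; trans isomer drawn) | C1C(=O)CC(=O)[C@@H](Oc2cc(C)cc(OCc3ccccc3)c2C(=O)OC)[C@@H]1CO[Si](c1ccccc1)(c1ccccc1)C(C)(C)C | intermediate
12 | methyl 2-(benzyloxy)-6-({6-[(tert-butyldiphenylsilyloxy)methyl]-4-methoxy-2-oxocyclohex-3-en-1-yl}oxy)-4-methylbenzoate (racemic; trans isomer drawn) | C1C(OC)=CC(=O)[C@@H](Oc2cc(C)cc(OCc3ccccc3)c2C(=O)OC)[C@@H]1CO[Si](c1ccccc1)(c1ccccc1)C(C)(C)C | intermediate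
13 | methyl 2-(benzyloxy)-6-({2-[(tert-butyldiphenylsilyloxy)methyl]-4-methoxy-6-oxocyclohexa-1,4-dien-1-yl}oxy)-4-methylbenzoate | C1C(OC)=CC(=O)C(Oc2cc(C)cc(OCc3ccccc3)c2C(=O)OC)=C1CO[Si](c1ccccc1)(c1ccccc1)C(C)(C)C | intermediate (not isolated)
14 | methyl 2-(benzyloxy)-6-{2-[(tert-butyldiphenylsilyloxy)methyl]-6-hydroxy-4-methoxyphenoxy}-4-methylbenzoate | COC(=O)c1c(OCc2ccccc2)cc(C)cc1Oc1c(O)cc(OC)cc1CO[Si](c1ccccc1)(c1ccccc1)C(C)(C)C | intermediate
15 | methyl 2-{2-[(tert-butyldiphenylsilyloxy)methyl]-6-hydroxy-4-methoxyphenoxy}-6-hydroxy-4-methylbenzoate | COC(=O)c1c(O)cc(C)cc1Oc1c(O)cc(OC)cc1CO[Si](c1ccccc1)(c1ccccc1)C(C)(C)C | intermediate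
16 | methyl 2-hydroxy-6-[2-hydroxy-6-(hydroxymethyl)-4-methoxyphenoxy]-4-methylbenzoate | COC(=O)c1c(O)cc(C)cc1Oc1c(O)cc(OC)cc1CO | intermediate
17 | palmitic acid (hexadecanoic acid) | CCCCCCCCCCCCCCCC(=O)O | starting material
18 | betaethrin E, methyl 2-{2-[(hexadecanoyloxy)methyl]-6-hydroxy-4-methoxyphenoxy}-6-hydroxy-4-methylbenzoate | CCCCCCCCCCCCCCCC(=O)OCc1cc(OC)cc(O)c1Oc1cc(C)cc(O)c1C(=O)OC | target

## Step count and least certain steps

Total: 10 steps. Longest linear sequence: 10 steps (1 → 18); 3, 5, 7 and 17 enter as purchased reagents.

**Step 4 (key step).** Conjugate addition to the α-oxygenated, β-substituted enone may be slow. Base-mediated deprotonation at the CH2OSi group with migration of the double bond could then consume 6. Closure of the C6 enolate onto the ring B ester, followed by methoxide-induced cleavage, could likewise consume 8 before the Claisen closure. The fallback sets out from 6 and returns at 11. A Mukaiyama–Michael addition of 1-(tert-butyldimethylsilyloxy)-1-methoxyethene to 6 (TiCl4, CH2Cl2, −78 °C, aqueous work-up) makes the C1–C2 bond under Lewis-acidic conditions with no free base and should give methyl 4-[3-(benzyloxy)-2-(methoxycarbonyl)-5-methylphenoxy]-3-[(tert-butyldiphenylsilyloxy)methyl]-5-oxohexanoate F1. Kinetic deprotonation of its methyl ketone with LiN(SiMe3)2 (2.2 equiv, THF, −78 → 0 °C) then closes the C3–C4 bond by intramolecular Claisen condensation and gives 11 directly, so step 5 is not needed.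

**Step 6.** Regiocontrol may be incomplete, with methanol also condensing at the C5 carbonyl next to C6, and the silyl ether may slowly be lost in acidic methanol. The fallback sets out from 11 and returns at 12. Irreversible O-methylation of the enolate of 11 (dimethyl sulfate, K2CO3, acetone, rt) should give 12 together with its regioisomer methyl 2-(benzyloxy)-6-({6-[(tert-butyldiphenylsilyloxy)methyl]-2-methoxy-4-oxocyclohex-2-en-1-yl}oxy)-4-methylbenzoate F2. The two are separated by chromatography, and F2 is hydrolysed with dilute HCl in THF back to 11 and resubmitted.

**Step 7.** Palladation at the fully substituted, oxygen-bearing C6 may be slow. The water formed can hydrolyse the vinylogous ester under the acidic conditions, and the phenol product can bind the catalyst. The fallback sets out from 12 and returns at 14. Kinetic deprotonation at C6 with LiN(iPr)2 (THF, −78 °C) and trapping with PhSeCl should give methyl 2-(benzyloxy)-6-({6-[(tert-butyldiphenylsilyloxy)methyl]-4-methoxy-2-oxo-1-(phenylselanyl)cyclohex-3-en-1-yl}oxy)-4-methylbenzoate F3. Oxidation with H2O2 (pyridine, CH2Cl2, 0 °C) gives methyl 2-(benzyloxy)-6-({1-(benzeneseleninyl)-6-[(tert-butyldiphenylsilyloxy)methyl]-4-methoxy-2-oxocyclohex-3-en-1-yl}oxy)-4-methylbenzoate F4. Its syn-elimination toward the C1–H gives dienone 13, which tautomerises to 14.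

**Step 2.** The O–H bond of 2 is hydrogen-bonded and hindered, so the carbenoid may be diverted into Wolff rearrangement, dimerisation, attack on the electron-rich arene or reaction with traces of water. The fallback sets out from 2 and returns at 6, by four reactions that never use a strong base beside the ring B ester:
- Williamson alkylation of 2 with chloroacetone (K2CO3, NaI, acetone, reflux) gives methyl 2-(benzyloxy)-4-methyl-6-(2-oxopropoxy)benzoate F5.
- Soft enolisation (Me3SiOTf, Et3N, CH2Cl2, 0 °C) toward the more acidic, aryloxy-bearing carbon gives methyl 2-(benzyloxy)-4-methyl-6-{[(1Z)-2-(trimethylsilyloxy)prop-1-en-1-yl]oxy}benzoate F6.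
- Mukaiyama aldol addition to aldehyde 5 (BF3·OEt2, CH2Cl2, −78 °C) gives methyl 2-(benzyloxy)-6-{[5-(tert-butyldiphenylsilyloxy)-4-hydroxy-2-oxopentan-3-yl]oxy}-4-methylbenzoate F7.
- Mesylation (MsCl, Et3N, CH2Cl2, 0 °C) gives methyl 2-(benzyloxy)-6-{[5-(tert-butyldiphenylsilyloxy)-4-(methanesulfonyloxy)-2-oxopentan-3-yl]oxy}-4-methylbenzoate F8, which eliminates with DBU by an E1cB pathway to 6.

**Step 10.** The benzylic oxyphosphonium ion may be captured by a phenol oxygen of a second molecule (benzyl aryl ether oligomers), or a phenol may be acylated in part. The fallback sets out from 16 and 17 and returns at 18. It is an enzymatic esterification with immobilised Candida antarctica lipase B (17, 4 Å molecular sieves, toluene, 50 °C). The lipase acylates primary alcohols and leaves phenols untouched; this fallback makes no new compound (F0).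

## Further compounds

F1 | step 4 | methyl 4-[3-(benzyloxy)-2-(methoxycarbonyl)-5-methylphenoxy]-3-[(tert-butyldiphenylsilyloxy)methyl]-5-oxohexanoate (mixture of diastereomers) | COC(=O)CC(CO[Si](c1ccccc1)(c1ccccc1)C(C)(C)C)C(Oc1cc(C)cc(OCc2ccccc2)c1C(=O)OC)C(C)=O
F2 | step 6 | methyl 2-(benzyloxy)-6-({6-[(tert-butyldiphenylsilyloxy)methyl]-2-methoxy-4-oxocyclohex-2-en-1-yl}oxy)-4-methylbenzoate (racemic; trans isomer drawn) | C1C(=O)C=C(OC)[C@@H](Oc2cc(C)cc(OCc3ccccc3)c2C(=O)OC)[C@@H]1CO[Si](c1ccccc1)(c1ccccc1)C(C)(C)C
F3 | step 7 | methyl 2-(benzyloxy)-6-({6-[(tert-butyldiphenylsilyloxy)methyl]-4-methoxy-2-oxo-1-(phenylselanyl)cyclohex-3-en-1-yl}oxy)-4-methylbenzoate (mixture of diastereomers) | C1C(OC)=CC(=O)C([Se]c2ccccc2)(Oc2cc(C)cc(OCc3ccccc3)c2C(=O)OC)C1CO[Si](c1ccccc1)(c1ccccc1)C(C)(C)C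
F4 | step 7 | methyl 2-(benzyloxy)-6-({1-(benzeneseleninyl)-6-[(tert-butyldiphenylsilyloxy)methyl]-4-methoxy-2-oxocyclohex-3-en-1-yl}oxy)-4-methylbenzoate (mixture of diastereomers) | C1C(OC)=CC(=O)C([Se](=O)c2ccccc2)(Oc2cc(C)cc(OCc3ccccc3)c2C(=O)OC)C1CO[Si](c1ccccc1)(c1ccccc1)C(C)(C)C
F5 | step 2 | methyl 2-(benzyloxy)-4-methyl-6-(2-oxopropoxy)benzoate | CC(=O)COc1cc(C)cc(OCc2ccccc2)c1C(=O)OC
F6 | step 2 | methyl 2-(benzyloxy)-4-methyl-6-{[(1Z)-2-(trimethylsilyloxy)prop-1-en-1-yl]oxy}benzoate | C/C(O[Si](C)(C)C)=C/Oc1cc(C)cc(OCc2ccccc2)c1C(=O)OC
F7 | step 2 | methyl 2-(benzyloxy)-6-{[5-(tert-butyldiphenylsilyloxy)-4-hydroxy-2-oxopentan-3-yl]oxy}-4-methylbenzoate (mixture of diastereomers) | CC(=O)C(Oc1cc(C)cc(OCc2ccccc2)c1C(=O)OC)C(O)CO[Si](c1ccccc1)(c1ccccc1)C(C)(C)C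
F8 | step 2 | methyl 2-(benzyloxy)-6-{[5-(tert-butyldiphenylsilyloxy)-4-(methanesulfonyloxy)-2-oxopentan-3-yl]oxy}-4-methylbenzoate (mixture of diastereomers) | CC(=O)C(Oc1cc(C)cc(OCc2ccccc2)c1C(=O)OC)C(OS(C)(=O)=O)CO[Si](c1ccccc1)(c1ccccc1)C(C)(C)C
F0 | step 10 | none | none
A1 | alternative 1 | 2-methoxy-6-{2-(methoxymethoxy)-4-methoxy-6-[(triisopropylsilyloxy)methyl]phenoxy}-4-methylbenzoic acid | COc1cc(C)cc(Oc2c(OCOC)cc(OC)cc2CO[Si](C(C)C)(C(C)C)C(C)C)c1C(=O)O
A2 | alternative 2 | methyl 2-{2-hydroxy-4-methoxy-6-[(tert-butyldimethylsilyloxy)methyl]phenoxy}-6-methoxy-4-methylbenzoate | COC(=O)c1c(OC)cc(C)cc1Oc1c(O)cc(OC)cc1CO[Si](C)(C)C(C)(C)C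
A3 | alternative 3 | methyl 2-{2-(benzyloxy)-6-[(tert-butyldimethylsilyloxy)methyl]-4-methoxyphenoxy}-6-methoxy-4-methylbenzoate | CC(C)(C)[Si](C)(C)OCc1cc(OC)cc(OCc2ccccc2)c1Oc1cc(C)cc(OC)c1C(=O)OC
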